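## The problem

The target is the flavone 13, 2-(4-hydroxy-2,5-dimethoxyphenyl)-5,7-dimethoxy-4H-chromen-4-one. A phloroglucinol-type ring A and a 2',4',5'-trioxygenated ring B are joined by the three carbons C2, C3 and C4 of the pyranone ring C, with O1 bridging C8a and C2. There is no stereocentre, so the tasks are regiochemical: the three-carbon link must be placed correctly, and one free phenol (4'-OH) must be told apart from four methyl ethers. Both arenes are very electron-rich, so C6 and C8 of ring A and C3' and C6' of ring B are open to electrophilic halogenation and to oxidants. The 5-methoxy group, peri to the C4 carbonyl, is the first ether lost under Lewis or strong Brønsted acids, and the finished pyranone is opened at C2 by hard nucleophiles. The arenes should therefore be joined under mild, preferably neutral conditions, and the 4'-phenol freed last without touching the methyl ethers. The enabling feature is that C2 and C4 both stand at the carbonyl oxidation level on either side of the C3 methine, which is exactly what a 3,5-diarylisoxazole stores in masked form. In addition, the ring A carbon that carries this link (C4a) lies between two oxygenated carbons (C5 and C8a), so a nitrile oxide placed there is shielded on both sides and should be long-lived.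

## Retrosynthesis

**O1–C2 (ring C).** Cutting O1–C2 of 13 by retro-cyclodehydration gives the o-hydroxyaryl 1,3-diketone 12. Exchanging its C4 oxygen for nitrogen gives the primary enaminone 11, the form in which the open chain is actually made. This cut is preferred over C2–C1' (arylation of a preformed chromone) or C4–C4a (acylation of a phloroglucinol ether). Acid closure of an o-hydroxyaryl 1,3-dicarbonyl needs only a proton and cannot give a regioisomer here, because ring B has no free ortho hydroxyl. Precursor 11 lacks ring C. The forward step must hydrolyse a vinylogous amide and dehydrate in warm dilute acid, which leaves the four methyl ethers, including the 5-methoxy group, alone.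

**N–O and two O–benzyl bonds.** In 11 the nitrogen on C4 and the oxygen on C2 are the two ends of a cleaved N–O bond, so 11 is the hydrogenolysis product of isoxazole 10, in which both phenols are also held as benzyl ethers. A chalcone would be one oxidation level too low and would need a late oxidation in the presence of two electron-rich arenes. A Baker–Venkataraman ester would need strong base on a doubly ortho-substituted acetophenone. The isoxazole holds C2 and C4 at the correct level in a neutral, aromatic, non-enolisable ring that can be purified and stored. The forward step asks one hydrogenation to cleave the N–O bond and both benzyl ethers without reducing the enaminone.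

**C3–C4 and the O–C2 bond of the isoxazole.** Isoxazole 10 is cut across the ring into nitrile oxide 4 and terminal alkyne 9. This is the convergent cut: it halves the molecule, and each half carries all of its aryl oxygens. The nitrile oxide is placed on ring A because there the dipole carbon has two ortho alkoxy groups, which suppress dimerisation. The reverse assignment would give a dipole with one ortho substituent and a hindered, doubly flanked alkyne. The price is that nitrogen ends on C4 and must later be hydrolysed off. Of the three dipole atoms only the carbon remains in 13: the dipole oxygen leaves C2 as water in the ring closure, and the C4 oxygen comes from water. The forward reaction must be regioselective for the 3,5-diaryl isomer and faster than the decay of the dipole.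

**Nitrile oxide 4.** The dipole is traced back by dehydrogenation to the E aldoxime 3, by condensation to aldehyde 2, and by O-benzylation to commercial 2-hydroxy-4,6-dimethoxybenzaldehyde 1. The three ring A oxygens are bought in place, with the one destined to become O1 already distinguished as the free phenol. A halogen-free oxidant is preferred for 3 to 4, because electrophilic halogen sources could attack C3 and C5 of the phloroglucinol ring.

**Alkyne 9.** The terminal alkyne carbon is removed by a retro one-carbon homologation to aldehyde 8. The formyl carbon is removed by a retro electrophilic formylation, through the iminium salt 7, to the benzyl ether 6, which comes from commercial 2,5-dimethoxyphenol 5. The formylation must go para to the benzyloxy group, the only position that is doubly activated and not flanked on both sides.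

## Roads not taken

Alternative 1: ring B grown on an ethynylchromone by benzannulation. The cut removes three bonds of ring B (C5'–C6', C1'–C2', C2'–C3'). In the forward sense the zerovalent chromium carbene complex pentacarbonyl[(1-tert-butoxyethenyl)(methoxy)methylidene]chromium A3 , formula (CO)5Cr=C(OMe)C(OtBu)=CH2, would react with 2-ethynyl-5,7-dimethoxy-4H-chromen-4-one A2 in a Dötz benzannulation. A CO ligand supplies C2', and the product would be the 2'-phenol 2-(4-tert-butoxy-2-hydroxy-5-methoxyphenyl)-5,7-dimethoxy-4H-chromen-4-one A1 with all ring B oxygens in place. O-Methylation of the 2'-phenol of A1 and acidolysis of its tert-butyl ether would finish the synthesis.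
- Merits: the mechanism fixes the positions of all three ring B oxygens. The 4'-oxygen is distinguished from the start without a separate protection step. One chromone could serve several ring B variants.
- Weak points: carbene A3 is a stoichiometric metal reagent that must be prepared separately. Alkyne A2 is electron-poor and conjugated, the kind that gives the benzannulation least cleanly, and it is a Michael acceptor. The chromone carrying rings A and C still has to be built conventionally first.
- Comparison: ring B with this oxygen pattern is available as a commercial arene, so building it atom by atom is a poor use of steps. The chosen plan uses no stoichiometric transition metal. It matches the built-in 4'-differentiation with a benzyl ether that is removed in the same hydrogenation that opens the isoxazole.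

Alternative 2: pyranopyrandione refolded into ring A. The cut is C5–C6 of ring A. The bis-pyrone 2-(4-benzyloxy-2,5-dimethoxyphenyl)-7-methyl-4H,5H-pyrano[4,3-b]pyran-4,5-dione A5 would be assembled from 4-hydroxy-6-methyl-2H-pyran-2-one A6 and a ring B acyl donor. Mg(OMe)2 in methanol would open the lactone of A5 to a keto ester, and its terminal methyl carbanion would acylate the C5 ester in a Claisen closure. The product would be 2-(4-benzyloxy-2,5-dimethoxyphenyl)-5,7-dihydroxy-4H-chromen-4-one A4 with ring A formed as the 5,7-diol. Double O-methylation of A4 would give 2-(4-benzyloxy-2,5-dimethoxyphenyl)-5,7-dimethoxy-4H-chromen-4-one A7 as the 4'-O-benzyl ether of the target, and hydrogenolysis would follow.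
- Merits: the folding is biomimetic, pyrone A6 is cheap, the base is mild, and ring A arises with unambiguous 5,7-oxygenation.
- Weak points: the step delivers two free phenols that the target needs as methyl ethers. The 5-OH of A4 is hydrogen-bonded to the C4 carbonyl and methylates only under forcing conditions. Assembly of A5 costs several steps of its own.
- Comparison: this road would be better for a 5,7-dihydroxy or differentially substituted ring A. For the dimethyl ether it makes two phenols and re-alkylates them, whereas the chosen plan buys them as methyl ethers in 1.

Alternative 3: trifluorobenzoyl acylation–SNAr annulation. The cuts are C3–C4 and O1–C8a. The lithium enolate of 1-(4-benzyloxy-2,5-dimethoxyphenyl)ethan-1-one A9 made with two equivalents of LiN(SiMe3)2 would be C-acylated by 2,4,6-trifluorobenzoyl chloride A10 to form C3–C4. On warming with K2CO3 the diketone enolate oxygen would displace an ortho fluoride and give 2-(4-benzyloxy-2,5-dimethoxyphenyl)-5,7-difluoro-4H-chromen-4-one A8 with the pyranone closed. NaOMe would exchange both fluorides of A8 to give A7 , and hydrogenolysis would give the target.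
- Merits: this is the shortest road, about five steps from 5, with ketone A9 made by Friedel–Crafts acetylation of 6 and acid chloride A10 bought. It needs no masked functionality and no phenol on ring A. Both fluorides of A8 are activated by the C4 carbonyl.
- Weak points: the methoxy groups are installed on the finished pyranone, which is itself electrophilic at C2 towards methoxide. The first methoxy group deactivates the ring towards the second exchange, so incomplete exchange is a risk. The enolate acylation can also give O-acylation or double acylation.
- Comparison: in step count this road is better than the chosen plan. The chosen plan has every aryl C–O bond present in commercial materials, a neutral key step with built-in regiochemistry, and no nucleophilic substitution on the base-sensitive chromone.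

Key step: step 7

Assumption: compounds 1 and 5 are taken as catalogue chemicals, and nitrile oxide 4 is treated as isolable by analogy with other benzonitrile oxides that carry two ortho substituents.

## Steps

Step 1
Reactants: 1 2-hydroxy-4,6-dimethoxybenzaldehyde
Product: 2 2-(benzyloxy)-4,6-dimethoxybenzaldehyde
Conditions: BnBr, K2CO3, DMF, 60 °C
Reagents that add atoms: benzyl bromide, BrCc1ccccc1
Why: Williamson ether synthesis; K2CO3 in DMF deprotonates the chelated phenol, and the phenoxide is alkylated by the benzylic bromide, the aldehyde being inert.

Step 2
Reactants: 2 2-(benzyloxy)-4,6-dimethoxybenzaldehyde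
Product: 3 (E)-2-(benzyloxy)-4,6-dimethoxybenzaldehyde oxime
Conditions: NH2OH·HCl, NaOAc, EtOH/H2O, 70 °C
Reagents that add atoms: hydroxylamine hydrochloride, Cl.NO
Why: Oxime condensation; warming overcomes the low electrophilicity of the donor-rich, doubly ortho-substituted aldehyde, and the E isomer is the thermodynamic product (the geometry is lost in step 3).

Step 3
Reactants: 3 (E)-2-(benzyloxy)-4,6-dimethoxybenzaldehyde oxime
Product: 4 2-(benzyloxy)-4,6-dimethoxybenzonitrile oxide
Conditions: PhI(OAc)2, TFA (cat.), MeOH, 0 °C; aq. NaHCO3 work-up, concentration below 30 °C
Reagents that add atoms: none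
Why: Dehydrogenation of an aldoxime to the nitrile oxide by a trivalent iodine oxidant; the halogen-free reagent avoids halogenation at the activated ring positions, and the two ortho alkoxy groups slow dimerisation enough for the dipole to be isolated.

Step 4
Reactants: 5 2,5-dimethoxyphenol
Product: 6 2-(benzyloxy)-1,4-dimethoxybenzene
Conditions: BnBr, K2CO3, acetone, reflux
Reagents that add atoms: benzyl bromide, BrCc1ccccc1
Why: Williamson ether synthesis on an unhindered phenol; the benzyl ether protects the future 4'-OH through formylation, homologation and cycloaddition.

Step 5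
Reactants: 6 2-(benzyloxy)-1,4-dimethoxybenzene
Product: 8 4-(benzyloxy)-2,5-dimethoxybenzaldehyde, via aryl dimethyliminium chloride 7 (not isolated)
Conditions: POCl3, DMF, 0 → 70 °C; then ice–water, aq. NaOH to pH 6–7
Reagents that add atoms: N,N-dimethylformamide, CN(C)C=O; water, O
Why: Vilsmeier–Haack formylation; the carbon para to the benzyloxy group and ortho to a methoxy group is doubly activated and unhindered, whereas the other doubly activated carbon lies between two substituents and the third is singly activated, as in the formylation of 1,2,4-trimethoxybenzene.

Step 6
Reactants: 8 4-(benzyloxy)-2,5-dimethoxybenzaldehyde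
Product: 9 1-(benzyloxy)-4-ethynyl-2,5-dimethoxybenzene
Conditions: dimethyl (1-diazo-2-oxopropyl)phosphonate, K2CO3, MeOH, rt
Reagents that add atoms: dimethyl (1-diazo-2-oxopropyl)phosphonate, CC(=O)C(=[N+]=[N-])P(=O)(OC)OC
Why: Seyferth–Gilbert homologation in the Ohira–Bestmann form; methanolysis releases the diazomethylphosphonate anion, which adds to the aldehyde, and loss of dimethyl phosphate and N2 followed by a 1,2-hydride shift of the alkylidene carbene gives the terminal alkyne under conditions that leave the aryl ethers alone.

Step 7
Reactants: 4 2-(benzyloxy)-4,6-dimethoxybenzonitrile oxide; 9 1-(benzyloxy)-4-ethynyl-2,5-dimethoxybenzene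
Product: 10 3-[2-(benzyloxy)-4,6-dimethoxyphenyl]-5-[4-(benzyloxy)-2,5-dimethoxyphenyl]isoxazole
Conditions: toluene, 80 °C (slight excess of 9)
Reagents that add atoms: none
Why: Nitrile oxide 4, a propargyl-type 1,3-dipole, and terminal alkyne 9 combine in a concerted, asynchronous Huisgen [3+2] cycloaddition in which the dipole carbon bonds to the terminal alkyne carbon (the future C3–C4 bond) and the dipole oxygen to the internal alkyne carbon (the oxygen on the future C2). The closest known reaction type is the thermal addition of isolable benzonitrile oxides bearing two ortho substituents to arylacetylenes, which gives 3,5-diarylisoxazoles. The five-membered ring closes by an intermolecular [4π+2π] cycloaddition with both new bonds formed in the same step, and the product is aromatic at once, so no oxidation follows. No stereocentre is formed. The selectivity needed is regiochemical (3,5- against 3,4-diaryl): the dipole carbon, crowded by two ortho alkoxy groups, avoids the aryl-bearing alkyne carbon, and the dominant frontier interaction (alkyne HOMO with its largest coefficient on the terminal carbon, dipole LUMO with its largest coefficient on carbon) points the same way. Chemoselectivity rests on the same ortho alkoxy groups, which slow dimerisation of 4 to the furoxan, on the absence of base, which disfavours 1,3-addition of the alkyne C–H, and on a temperature below that at which hindered nitrile oxides rearrange to isocyanates.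

Step 8
Reactants: 10 3-[2-(benzyloxy)-4,6-dimethoxyphenyl]-5-[4-(benzyloxy)-2,5-dimethoxyphenyl]isoxazole
Product: 11 (Z)-3-amino-3-(2-hydroxy-4,6-dimethoxyphenyl)-1-(4-hydroxy-2,5-dimethoxyphenyl)prop-2-en-1-one
Conditions: H2 (1–3 atm), 10% Pd/C, EtOAc/EtOH, rt
Reagents that add atoms: none
Why: Catalytic hydrogenolysis; the weak isoxazole N–O bond is cleaved to the Z β-enaminone, whose geometry is inherited from the ring and held by an N–H···O=C hydrogen bond, and both aryl benzyl ethers are cleaved to toluene, while the vinylogous amide resists further reduction under these mild conditions.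

Step 9
Reactants: 11 (Z)-3-amino-3-(2-hydroxy-4,6-dimethoxyphenyl)-1-(4-hydroxy-2,5-dimethoxyphenyl)prop-2-en-1-one
Product: 13 2-(4-hydroxy-2,5-dimethoxyphenyl)-5,7-dimethoxy-4H-chromen-4-one, via 1,3-diketone 12 (not isolated)
Conditions: 2 M aq. HCl, EtOH, 70 °C
Reagents that add atoms: water, O
Why: Acid hydrolysis of the primary vinylogous amide (C-protonation, addition of water, loss of ammonia) gives the o-hydroxyaryl 1,3-diketone, which closes by addition of the ring A phenol to the ring B ketone and dehydration, as in the last stage of a Baker–Venkataraman flavone synthesis; ring B has no free ortho hydroxyl, so only this closure is possible, and dilute acid at this temperature should spare the 5-methoxy group.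

## Compound list

1 | 2-hydroxy-4,6-dimethoxybenzaldehyde | COc1cc(O)c(C=O)c(OC)c1 | starting material
2 | 2-(benzyloxy)-4,6-dimethoxybenzaldehyde | COc1cc(OC)c(C=O)c(OCc2ccccc2)c1 | intermediate
3 | (E)-2-(benzyloxy)-4,6-dimethoxybenzaldehyde oxime | COc1cc(OC)c(/C=N/O)c(OCc2ccccc2)c1 | intermediate
4 | 2-(benzyloxy)-4,6-dimethoxybenzonitrile oxide | COc1cc(OC)c(C#[N+][O-])c(OCc2ccccc2)c1 | intermediate
5 | 2,5-dimethoxyphenol | COc1ccc(OC)c(O)c1 | starting material
6 | 2-(benzyloxy)-1,4-dimethoxybenzene | COc1ccc(OC)c(OCc2ccccc2)c1 | intermediate
7 | N-[4-(benzyloxy)-2,5-dimethoxybenzylidene]-N-methylmethanaminium chloride | C[N+](C)=Cc1cc(OC)c(OCc2ccccc2)cc1OC.[Cl-] | intermediate (not isolated)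
8 | 4-(benzyloxy)-2,5-dimethoxybenzaldehyde | O=Cc1cc(OC)c(OCc2ccccc2)cc1OC | intermediate
9 | 1-(benzyloxy)-4-ethynyl-2,5-dimethoxybenzene | C#Cc1cc(OC)c(OCc2ccccc2)cc1OC | intermediate
10 | 3-[2-(benzyloxy)-4,6-dimethoxyphenyl]-5-[4-(benzyloxy)-2,5-dimethoxyphenyl]isoxazole | COc1cc(OC)c(-c2cc(-c3cc(OC)c(OCc4ccccc4)cc3OC)on2)c(OCc2ccccc2)c1 | intermediate
11 | (Z)-3-amino-3-(2-hydroxy-4,6-dimethoxyphenyl)-1-(4-hydroxy-2,5-dimethoxyphenyl)prop-2-en-1-one | COc1cc(O)c(/C(N)=C/C(=O)c2cc(OC)c(O)cc2OC)c(OC)c1 | intermediate
12 | 1-(2-hydroxy-4,6-dimethoxyphenyl)-3-(4-hydroxy-2,5-dimethoxyphenyl)propane-1,3-dione | COc1cc(O)c(C(=O)CC(=O)c2cc(OC)c(O)cc2OC)c(OC)c1 | intermediate (not isolated)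
13 | 2-(4-hydroxy-2,5-dimethoxyphenyl)-5,7-dimethoxy-4H-chromen-4-one | COc1cc(OC)c2c(=O)cc(-c3cc(OC)c(O)cc3OC)oc2c1 | target

## Step count and risks

Total: 9 steps. Longest linear sequence: 6 steps (1 → 2 → 3 → 4 → 10 → 11 → 13; the ring B branch 5 → 6 → 8 → 9 → 10 → 11 → 13 is equally long).

**Step 7 (key step).**
- Risk: the cycloaddition may be slow. The dipole carbon is shielded by two ortho alkoxy groups and the alkyne is donor-rich and ortho-substituted. Thermal rearrangement of the nitrile oxide to the isocyanate, or 1,3-addition of the alkyne C–H across the dipole to an open-chain alkynyl oxime, could then take a share.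
- Fallback: use the more reactive alkene and aromatise afterwards. From aldehyde 8, Wittig methylenation (Ph3PCH3Br, KOtBu, THF) should give 1-(benzyloxy)-4-ethenyl-2,5-dimethoxybenzene F1 as the dipolarophile. The cycloaddition of F1 with 4 in toluene at 40–60 °C is as a rule faster for a monosubstituted alkene and equally 5-selective, and it cannot give the C–H addition product. It should give racemic 3-[2-(benzyloxy)-4,6-dimethoxyphenyl]-5-[4-(benzyloxy)-2,5-dimethoxyphenyl]-4,5-dihydroisoxazole F2 as the cycloadduct. Dehydrogenation of F2 with activated MnO2 in refluxing toluene (or with DDQ) returns to the route at isoxazole 10. The fallback sets out from 8 and 4 and rejoins at 10.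

**Step 8.**
- Risk: the three hydrogenolyses may not keep pace. Debenzylation is fast, but the basic, chelating product can slow the catalyst so that N–O cleavage stalls. Forcing it risks saturation of the enaminone C=C.
- Fallback: separate the two tasks. From 10, reductive N–O cleavage with hexacarbonylmolybdenum, Mo(CO)6, in MeCN/H2O at reflux (a stoichiometric zerovalent molybdenum reductant that does not touch benzyl ethers) should give (Z)-3-amino-3-[2-(benzyloxy)-4,6-dimethoxyphenyl]-1-[4-(benzyloxy)-2,5-dimethoxyphenyl]prop-2-en-1-one F3 with both benzyl ethers intact. Hydrogenolysis of the two benzyl ethers of F3 alone (H2, Pd/C, EtOAc/EtOH) then gives 11. The fallback sets out from 10 and rejoins at 11.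

**Step 3.**
- Risk: the nitrile oxide may be lost during work-up and concentration, through dimerisation to the furoxan or addition of methanol or acetic acid. The oxidant may also attack the electron-rich ring.
- Fallback: generate the dipole by dehydrohalogenation in the presence of its partner. From oxime 3, one equivalent of N-chlorosuccinimide in DMF at 0 °C should give (Z)-2-(benzyloxy)-N-hydroxy-4,6-dimethoxybenzimidoyl chloride F4 as the dipole precursor. Slow addition of Et3N to F4 and alkyne 9 in CH2Cl2 liberates nitrile oxide 4 at low stationary concentration, and it is consumed in the same flask as in step 7. This variant gives up the halogen-free oxidant. In DMF the aldoxime carbon is as a rule chlorinated before an activated ring position, but ring chlorination at C3 or C5 is the known limitation, so the reagent is held to one equivalent at low temperature. The fallback sets out from 3 and rejoins at 4, which is not isolated, and so at isoxazole 10.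

**Step 6.**
- Risk: the diazomethylphosphonate anion may add slowly to an aldehyde that a para and an ortho oxygen donor make a poor electrophile, so the base-labile diazo reagent decomposes first.
- Fallback: bypass the aldehyde by cross-coupling. From ether 6, iodination para to the benzyloxy group (N-iodosuccinimide, cat. TFA, MeCN) should give 1-(benzyloxy)-4-iodo-2,5-dimethoxybenzene F5 as the coupling partner. Sonogashira coupling of F5 with ethynyltrimethylsilane (Pd(PPh3)2Cl2, CuI, Et3N, THF, 50 °C) should give {[4-(benzyloxy)-2,5-dimethoxyphenyl]ethynyl}trimethylsilane F6 as the protected alkyne. Desilylation of F6 with K2CO3 in MeOH gives alkyne 9. The fallback sets out from 6 and rejoins at 9.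

## Further compounds

F1 | step 7 | 1-(benzyloxy)-4-ethenyl-2,5-dimethoxybenzene | C=Cc1cc(OC)c(OCc2ccccc2)cc1OC
F2 | step 7 | racemic 3-[2-(benzyloxy)-4,6-dimethoxyphenyl]-5-[4-(benzyloxy)-2,5-dimethoxyphenyl]-4,5-dihydroisoxazole | COc1cc(OC)c(C2=NOC(c3cc(OC)c(OCc4ccccc4)cc3OC)C2)c(OCc2ccccc2)c1
F3 | step 8 | (Z)-3-amino-3-[2-(benzyloxy)-4,6-dimethoxyphenyl]-1-[4-(benzyloxy)-2,5-dimethoxyphenyl]prop-2-en-1-one | COc1cc(OCc2ccccc2)c(/C(N)=C/C(=O)c2cc(OC)c(OCc3ccccc3)cc2OC)c(OC)c1
F4 | step 3 | (Z)-2-(benzyloxy)-N-hydroxy-4,6-dimethoxybenzimidoyl chloride | COc1cc(OC)c(/C(Cl)=N/O)c(OCc2ccccc2)c1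
F5 | step 6 | 1-(benzyloxy)-4-iodo-2,5-dimethoxybenzene | COc1cc(OCc2ccccc2)c(OC)cc1I
F6 | step 6 | {[4-(benzyloxy)-2,5-dimethoxyphenyl]ethynyl}trimethylsilane | COc1cc(OCc2ccccc2)c(OC)cc1C#C[Si](C)(C)C
A1 | alternative 1 | 2-(4-tert-butoxy-2-hydroxy-5-methoxyphenyl)-5,7-dimethoxy-4H-chromen-4-one | CC(C)(C)Oc1cc(O)c(-c2cc(=O)c3c(OC)cc(OC)cc3o2)cc1OC
A2 | alternative 1 | 2-ethynyl-5,7-dimethoxy-4H-chromen-4-one | C#Cc1cc(=O)c2c(OC)cc(OC)cc2o1
A3 | alternative 1 | pentacarbonyl[(1-tert-butoxyethenyl)(methoxy)methylidene]chromium, (CO)5Cr=C(OMe)C(OtBu)=CH2 | COC(=[Cr](=C=O)(=C=O)(=C=O)(=C=O)=C=O)C(=C)OC(C)(C)C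
A4 | alternative 2 | 2-(4-benzyloxy-2,5-dimethoxyphenyl)-5,7-dihydroxy-4H-chromen-4-one | Oc1cc(O)c2c(=O)cc(-c3cc(OC)c(OCc4ccccc4)cc3OC)oc2c1
A5 | alternative 2 | 2-(4-benzyloxy-2,5-dimethoxyphenyl)-7-methyl-4H,5H-pyrano[4,3-b]pyran-4,5-dione | Cc1cc2oc(-c3cc(OC)c(OCc4ccccc4)cc3OC)cc(=O)c2c(=O)o1
A6 | alternative 2 | 4-hydroxy-6-methyl-2H-pyran-2-one | Cc1cc(O)cc(=O)o1
A7 | alternative 2 | 2-(4-benzyloxy-2,5-dimethoxyphenyl)-5,7-dimethoxy-4H-chromen-4-one | COc1cc(OC)c2c(=O)cc(-c3cc(OC)c(OCc4ccccc4)cc3OC)oc2c1
A8 | alternative 3 | 2-(4-benzyloxy-2,5-dimethoxyphenyl)-5,7-difluoro-4H-chromen-4-one | O=c1cc(-c2cc(OC)c(OCc3ccccc3)cc2OC)oc2cc(F)cc(F)c12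
A9 | alternative 3 | 1-(4-benzyloxy-2,5-dimethoxyphenyl)ethan-1-one | CC(=O)c1cc(OC)c(OCc2ccccc2)cc1OC
A10 | alternative 3 | 2,4,6-trifluorobenzoyl chloride | O=C(Cl)c1c(F)cc(F)cc1F
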